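A flat run says that a flask has stopped, not why it stopped, and a flat run read as balance predicts differently from one read as dead catalyst.

| flask | starting material | catalyst | temperature | remark | time |
|---|---|---|---|---|---|
| amber | 0.20 M | 0.11 mol% | −5 °C | run made earlier |  |
| grey | 0.20 M | 0.18 mol% | 28 °C | run made earlier |  |
| Monday's | 0.20 M | 0.08 mol% | 10 °C |  | 25 d |
| Thursday's | 0.20 M | 0.08 mol% | −20 °C |  | 25 d |
| Saturday's | 0.20 M | 0.08 mol% |  | at −20 °C until 8.0 d, from then on at 40 °C | 25 d |
| Wednesday's | 0.20 M | 0.08 mol% | 40 °C |  | 25 d |

| run | time / d | target / % | starting material / % |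
|---|---|---|---|
| amber | 10.0 | 38.7 | 53.0 |
| amber | 20.0 | 36.6 | 52.5 |
| amber | 30.0 | 39.6 | 50.8 |
| amber | 40.0 | 38.6 | 55.0 |
| amber | 50.0 | 38.2 | 51.6 |
| amber | 60.0 | 39.7 | 51.1 |
| grey | 1.04 | 16.2 | 61.5 |
| grey | 1.67 | 14.9 | 62.0 |
| grey | 2.50 | 14.7 | 63.8 |
| grey | 4.00 | 16.0 | 62.0 |
| grey | 8.00 | 17.4 | 62.5 |
| grey | 12.0 | 16.7 | 60.1 |

(readings scatter by 1 percentage point)



- the best flask by amount of target, in percent of the starting material charged; "all alike" if 1.5 percentage points covers them all (Monday's / Thursday's / Saturday's / Wednesday's / all alike)
- amount of target at the end, in percent of the starting material charged, Monday's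
- amount of target at the end, in percent of the starting material charged, Thursday's
- amount of target at the end, in percent of the starting material charged, Saturday's
- amount of target at the end, in percent of the starting material charged, Wednesday's

1. Amber and grey show no trend beyond their scatter from their first readings. Taken as balance, which heeds no loading, they give two ratios to starting material. Target gives r, 0.737 in amber and 0.258 in grey. The unread remainder gives s, 0.174 and 0.355.

2. The integrated van 't Hoff law makes each logarithm straight in inverse temperature. Read from these scattered ratios, making target releases about 21.4 kJ mol⁻¹, and making the remainder absorbs about 14.5 kJ mol⁻¹.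

3. For Thursday's, r comes to 1.30 and s to 0.118. Dividing r by the sum of one, r and s gives 53.8 %. This is the plateau share of target, the share expected under thermodynamic control.

4. Monday's plateau share is 26.3 %, and Wednesday's is 11.4 %. Saturday's stays hot for 17.0 d, longer than the time of grey's first reading, though grey differs from it in temperature and loading, and my reckoning takes Saturday's to end at Wednesday's value. In this reckoning Thursday's leads.

5. Turned round, with Monday's at its plateau, Monday's wins if Thursday's covers less than 48.9 % of its way to plateau. An exponential approach does that in 25 d if the half-life exceeds 25.9 d. Amber, flat within its scatter from 10.0 d, is taken to have passed 3 half-lives by then, which puts its half-life at about 3.33 d, shorter than that limit. Thursday's half-life would have to be 7.78 times this estimate for amber. The readings cannot exclude this, but my reckoning stays at plateau.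

6. The forecast gives Monday's 22 %, Thursday's 40 %, Saturday's 16 % and Wednesday's 8 %, best Thursday's. It lowers Thursday's below my figure with the words “25 d may not be enough”.

7. The flasks give Monday's 26.5 %, Thursday's 53.6 %, Saturday's 11.7 % and Wednesday's 11.7 %, so Thursday's is best.

8. catalyst ⇌ dormant form (K = 1.30, k = 7.40 × 10⁻⁴ min⁻¹, Ea = 75.0 kJ mol⁻¹, ΔH = −19.0 kJ mol⁻¹); starting material ⇌ target (K = 1.30, k = 0.00330 min⁻¹, Ea = 81.0 kJ mol⁻¹, ΔH = −21.0 kJ mol⁻¹); target + catalyst ⇌ isomer of the product + catalyst, rate k3*[catalyst]*[target] forward; the back reaction follows from the equilibrium constant (K = 0.0960, k = 3.00 M⁻¹ min⁻¹, Ea = 40.0 kJ mol⁻¹, ΔH = 35.0 kJ mol⁻¹); isomer of the product ⇌ starting material (k = 2.70 × 10⁻⁵ min⁻¹, Ea = 85.0 kJ mol⁻¹); (constants at −20 °C)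

9. Thursday's already holds 53.6 % at 12.5 d. In Thursday's, the half-life of target by its forward turning into isomer of the product alone, 1.1 d at 0.0869 d, is short against 25 d. For a neighbour like Thursday's at −45 °C, the plateau share reckoned from amber and grey is 78.9 %, and at 25.0 d that flask holds 69.8 %, which is 9.1 percentage points short of the reckoned share.

The runs are calculated with constants of no real substance, and the scatter is random.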